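**Retrosynthetic overview**

1. Target 23 ⇐ tribenzyl ether 22 (hydrogenolysis) ⇐ 8-bromide 21 (copper-catalysed methoxylation) ⇐ flavone 20 (bromination of the C8–H).
2. Flavone 20 ⇐ silyl triflate 10 + acid 17. Ring C is cut at C8a–O1, C4a–C4 and O1–C2: the first two bonds come from insertion of a ring A aryne into the carboxyl C–O bond, the third from addition–elimination at the β-methoxy carbon.
3. Feature: in ring A, C8a (bearing O1) and C4a (bearing the C4 carbonyl) are neighbours, and C4a is flanked by the C5 oxygen. Ring A can therefore enter as a C4a≡C8a aryne, polarised by the C5 benzyloxy group so that oxygen goes to C8a and the acyl carbon to C4a. C8 stays C–H so that only one alkoxy group flanks the aryne.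
4. 10 ⇐ methyl 3,5-dihydroxy-4-methoxybenzoate (benzylation, ester to aldehyde, Baeyer–Villiger to the phenol, ortho-bromination, retro-Brook silyl shift, triflation). 17 ⇐ methyl methoxyacetate + 4-(benzyloxy)benzoyl chloride (Claisen acylation, O-methylation, saponification).
5. Ring order: rings A and B are bought as benzenoid starting materials; ring C (the pyranone) is the only ring built, in step 10.

Key step: step 10

Remark: the target has no stereocentre; the enol ether geometry of 16, 17 and 19 is drawn E but is lost on ring closure, so an E/Z mixture would be carried forward unseparated.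

**Route**

Step 1
Reactants: 1 methyl 3,5-dihydroxy-4-methoxybenzoate
Product: 2 methyl 3,5-bis(benzyloxy)-4-methoxybenzoate
Conditions: BnBr (2.4 equiv), K2CO3 (3 equiv), DMF, 60 °C
Reagents that add atoms: benzyl bromide, BrCc1ccccc1
Why: Williamson etherification of the two equivalent phenols should proceed cleanly, the ester and the aryl methyl ether being inert to carbonate.

Step 2
Reactants: 2 methyl 3,5-bis(benzyloxy)-4-methoxybenzoate
Product: 3 [3,5-bis(benzyloxy)-4-methoxyphenyl]methanol
Conditions: LiAlH4, THF, 0 °C to rt; aqueous NaOH work-up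
Reagents that add atoms: none
Why: Hydride reduction of an aryl ester to the benzylic alcohol is standard and leaves benzyl and methyl aryl ethers untouched.

Step 3
Reactants: 3 [3,5-bis(benzyloxy)-4-methoxyphenyl]methanol
Product: 4 3,5-bis(benzyloxy)-4-methoxybenzaldehyde
Conditions: MnO2 (excess), CH2Cl2, rt
Reagents that add atoms: none
Why: MnO2 oxidises benzylic alcohols selectively to aldehydes without over-oxidation.

Step 4
Reactants: 4 3,5-bis(benzyloxy)-4-methoxybenzaldehyde
Product: 6 3,5-bis(benzyloxy)-4-methoxyphenol, via aryl formate 5 (not isolated)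
Conditions: mCPBA, CH2Cl2, 0 °C to rt; then K2CO3 (cat.), MeOH, rt
Reagents that add atoms: 3-chloroperoxybenzoic acid, OOC(=O)c1cccc(Cl)c1
Why: Baeyer–Villiger oxidation of an electron-rich benzaldehyde proceeds with aryl migration to the formate, which methanolysis should convert into the phenol.

Step 5
Reactants: 6 3,5-bis(benzyloxy)-4-methoxyphenol
Product: 7 3,5-bis(benzyloxy)-2-bromo-4-methoxyphenol
Conditions: NBS (1.0 equiv), CH2Cl2, −78 to 0 °C
Reagents that add atoms: N-bromosuccinimide, O=C1CCC(=O)N1Br
Why: Electrophilic bromination of the phenol can give only one monobromide, since the two free positions are equivalent and each lies ortho to the hydroxyl; one equivalent at low temperature should limit dibromination.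

Step 6
Reactants: 7 3,5-bis(benzyloxy)-2-bromo-4-methoxyphenol
Product: 10 3,5-bis(benzyloxy)-4-methoxy-2-(trimethylsilyl)phenyl trifluoromethanesulfonate, via aryl trimethylsilyl ether 8 (not isolated), via lithium 2-silylphenoxide 9 (not isolated)
Conditions: (Me3Si)2NH, THF, 70 °C, then evaporate; n-BuLi, THF, −100 °C; Tf2O, −100 °C to rt
Reagents that add atoms: hexamethyldisilazane, C[Si](C)(C)N[Si](C)(C)C; trifluoromethanesulfonic anhydride, O=S(=O)(OS(=O)(=O)C(F)(F)F)C(F)(F)F
Why: O-silylation, bromine–lithium exchange and 1,3 O-to-C silyl shift (retro-Brook rearrangement) place the silyl group on the carbon between the oxygen functions, and the lithium phenoxide is trapped by Tf2O, the standard one-pot route to ortho-silylaryl triflates.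

Step 7
Reactants: 11 methyl methoxyacetate; 12 4-(benzyloxy)benzoyl chloride
Product: 14 methyl 3-[4-(benzyloxy)phenyl]-2-methoxy-3-oxopropanoate (racemic), via lithium ester enolate 13 (not isolated)
Conditions: 11 (2.1 equiv), LiN(iPr)2 (commercial solution, 2.1 equiv), THF, −78 °C; then 12 (1.0 equiv), −78 to 0 °C; aqueous NH4Cl
Reagents that add atoms: none
Why: Claisen-type C-acylation of a preformed lithium ester enolate by an acid chloride should give the β-keto ester, the second equivalent of enolate taking up the acidic product proton; the new stereocentre forms racemic and is erased in step 8.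

Step 8
Reactants: 14 methyl 3-[4-(benzyloxy)phenyl]-2-methoxy-3-oxopropanoate
Product: 16 methyl (E)-3-[4-(benzyloxy)phenyl]-2,3-dimethoxyprop-2-enoate, via potassium enolate 15 (not isolated)
Conditions: KN(SiMe3)2 (1.1 equiv), THF/DMPU, −78 °C; MeOTf (1.2 equiv), −78 to 0 °C
Reagents that add atoms: methyl trifluoromethanesulfonate, COS(=O)(=O)C(F)(F)F
Why: O-alkylation of a dissociated potassium β-keto ester enolate by a hard methylating agent in a dipolar medium should be favoured over C-alkylation, the more so as the carbon terminus is substituted.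

Step 9
Reactants: 16 methyl (E)-3-[4-(benzyloxy)phenyl]-2,3-dimethoxyprop-2-enoate
Product: 17 (E)-3-[4-(benzyloxy)phenyl]-2,3-dimethoxyprop-2-enoic acid
Conditions: LiOH·H2O (3 equiv), THF/MeOH/H2O, 50 °C; then cold 1 M HCl to pH 4
Reagents that add atoms: lithium hydroxide, [Li+].[OH-]
Why: Saponification by acyl–oxygen cleavage should give the acid, the push–pull enol ether tolerating brief cold, mild acidification.

Step 10
Reactants: 10 3,5-bis(benzyloxy)-4-methoxy-2-(trimethylsilyl)phenyl trifluoromethanesulfonate; 17 (E)-3-[4-(benzyloxy)phenyl]-2,3-dimethoxyprop-2-enoic acid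
Product: 20 5,7-bis(benzyloxy)-2-[4-(benzyloxy)phenyl]-3,6-dimethoxy-4H-chromen-4-one, via aryne 18 (not isolated), via cesium 2-acylphenoxide 19 (not isolated)
Conditions: 10 (1.5 equiv), 17 (1.0 equiv), CsF (4 equiv), THF, 125 °C, sealed tube
Reagents that add atoms: none
Why: Fluoride removes the silyl group of 10 and triflate leaves to give aryne 18; the carboxylate of 17 adds at the aryne carbon remote from the flanking benzyloxy group (future C8a), leaving the aryl anion on the carbon next to that oxygen (future C4a), where the C–O dipole stabilises it. The anion attacks the ester carbonyl just formed through a four-membered alkoxide that opens to the ortho-acylphenoxide 19, so the carboxyl C–O bond is inserted across the aryne (C8a–O1 and C4a–C4). This is the known aryne insertion into the C–O bond of carboxylic acids, which with unsaturated acids continues by conjugate closure to chromanones and flavones. Ring C then closes by 6-endo-trig attack of the phenoxide oxygen on the methoxy-bearing β-carbon and loss of methoxide (addition–elimination), forming O1–C2 and restoring the C2=C3 bond, both alkene geometries converging through the enolate. No stereocentre is formed. The selectivity needed is regiochemical and is secured by the single benzyloxy group beside the aryne, the other flank being C–H; hot THF is chosen because it favours acyl transfer over protonation of the aryl anion.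

Step 11
Reactants: 20 5,7-bis(benzyloxy)-2-[4-(benzyloxy)phenyl]-3,6-dimethoxy-4H-chromen-4-one
Product: 21 5,7-bis(benzyloxy)-2-[4-(benzyloxy)phenyl]-8-bromo-3,6-dimethoxy-4H-chromen-4-one
Conditions: NBS (1.05 equiv), DMF, 0 °C to rt, dark
Reagents that add atoms: N-bromosuccinimide, O=C1CCC(=O)N1Br
Why: Electrophilic bromination should go to C8, the only C–H of ring A, activated by O1 and the 7-benzyloxy group (ortho) and the 5-benzyloxy group (para), while ring B is deactivated by conjugation with the pyranone.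

Step 12
Reactants: 21 5,7-bis(benzyloxy)-2-[4-(benzyloxy)phenyl]-8-bromo-3,6-dimethoxy-4H-chromen-4-one
Product: 22 5,7-bis(benzyloxy)-2-[4-(benzyloxy)phenyl]-3,6,8-trimethoxy-4H-chromen-4-one
Conditions: NaOMe (excess, solution in MeOH), CuBr (0.3 equiv), DMF, 110 °C
Reagents that add atoms: sodium methoxide, [Na+].[O-]C
Why: Ullmann-type copper-catalysed methoxylation of an electron-rich aryl bromide is an established way to turn bromoflavones into methoxyflavones, and benzyl ethers are stable to methoxide.

Step 13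
Reactants: 22 5,7-bis(benzyloxy)-2-[4-(benzyloxy)phenyl]-3,6,8-trimethoxy-4H-chromen-4-one
Product: 23 5,7-dihydroxy-2-(4-hydroxyphenyl)-3,6,8-trimethoxy-4H-chromen-4-one
Conditions: H2 (1 atm), 10% Pd/C, EtOAc/MeOH, rt
Reagents that add atoms: none
Why: Hydrogenolysis should cleave the three benzyl aryl ethers while the tetrasubstituted C2=C3 bond and the methyl ethers stay intact at atmospheric pressure.

**Compound list**

1 | methyl 3,5-dihydroxy-4-methoxybenzoate | COC(=O)c1cc(O)c(OC)c(O)c1 | starting material
2 | methyl 3,5-bis(benzyloxy)-4-methoxybenzoate | COC(=O)c1cc(OCc2ccccc2)c(OC)c(OCc2ccccc2)c1 | intermediate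
3 | [3,5-bis(benzyloxy)-4-methoxyphenyl]methanol | OCc1cc(OCc2ccccc2)c(OC)c(OCc2ccccc2)c1 | intermediate
4 | 3,5-bis(benzyloxy)-4-methoxybenzaldehyde | O=Cc1cc(OCc2ccccc2)c(OC)c(OCc2ccccc2)c1 | intermediate
5 | 3,5-bis(benzyloxy)-4-methoxyphenyl formate (not isolated) | O=COc1cc(OCc2ccccc2)c(OC)c(OCc2ccccc2)c1 | intermediate
6 | 3,5-bis(benzyloxy)-4-methoxyphenol | Oc1cc(OCc2ccccc2)c(OC)c(OCc2ccccc2)c1 | intermediate
7 | 3,5-bis(benzyloxy)-2-bromo-4-methoxyphenol | Oc1cc(OCc2ccccc2)c(OC)c(OCc2ccccc2)c1Br | intermediate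
8 | [3,5-bis(benzyloxy)-2-bromo-4-methoxyphenoxy]trimethylsilane (not isolated) | C[Si](C)(C)Oc1cc(OCc2ccccc2)c(OC)c(OCc2ccccc2)c1Br | intermediate
9 | lithium 3,5-bis(benzyloxy)-4-methoxy-2-(trimethylsilyl)phenoxide (not isolated) | [Li+].[O-]c1cc(OCc2ccccc2)c(OC)c(OCc2ccccc2)c1[Si](C)(C)C | intermediate
10 | 3,5-bis(benzyloxy)-4-methoxy-2-(trimethylsilyl)phenyl trifluoromethanesulfonate | COc1c(OCc2ccccc2)cc(OS(=O)(=O)C(F)(F)F)c([Si](C)(C)C)c1OCc1ccccc1 | intermediate
11 | methyl methoxyacetate | COCC(=O)OC | starting material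
12 | 4-(benzyloxy)benzoyl chloride | O=C(Cl)c1ccc(OCc2ccccc2)cc1 | starting material
13 | lithium (E)-1,2-dimethoxyethen-1-olate, enolate oxygen cis to the 2-methoxy group (not isolated) | [Li+].[O-]/C(OC)=C\OC | intermediate
14 | methyl 3-[4-(benzyloxy)phenyl]-2-methoxy-3-oxopropanoate (racemic) | COC(C(=O)OC)C(=O)c1ccc(OCc2ccccc2)cc1 | intermediate
15 | potassium (E)-1-[4-(benzyloxy)phenyl]-2,3-dimethoxy-3-oxoprop-1-en-1-olate (not isolated) | [K+].[O-]/C(c1ccc(OCc2ccccc2)cc1)=C(/OC)C(=O)OC | intermediate
16 | methyl (E)-3-[4-(benzyloxy)phenyl]-2,3-dimethoxyprop-2-enoate | CO/C(=C(/OC)C(=O)OC)c1ccc(OCc2ccccc2)cc1 | intermediate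
17 | (E)-3-[4-(benzyloxy)phenyl]-2,3-dimethoxyprop-2-enoic acid | CO/C(=C(/OC)C(=O)O)c1ccc(OCc2ccccc2)cc1 | intermediate
18 | 3,5-bis(benzyloxy)-4-methoxybenzyne (1,2-didehydrobenzene, not isolated) | COC1=C(OCc2ccccc2)C#CC=C1OCc1ccccc1 | intermediate
19 | cesium 3,5-bis(benzyloxy)-2-{(E)-3-[4-(benzyloxy)phenyl]-2,3-dimethoxyprop-2-enoyl}-4-methoxyphenoxide (not isolated) | [Cs+].[O-]c1cc(OCc2ccccc2)c(OC)c(OCc2ccccc2)c1C(=O)/C(OC)=C(\OC)c1ccc(OCc2ccccc2)cc1 | intermediate
20 | 5,7-bis(benzyloxy)-2-[4-(benzyloxy)phenyl]-3,6-dimethoxy-4H-chromen-4-one | COc1c(-c2ccc(OCc3ccccc3)cc2)oc2cc(OCc3ccccc3)c(OC)c(OCc3ccccc3)c2c1=O | intermediate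
21 | 5,7-bis(benzyloxy)-2-[4-(benzyloxy)phenyl]-8-bromo-3,6-dimethoxy-4H-chromen-4-one | COc1c(-c2ccc(OCc3ccccc3)cc2)oc2c(Br)c(OCc3ccccc3)c(OC)c(OCc3ccccc3)c2c1=O | intermediate
22 | 5,7-bis(benzyloxy)-2-[4-(benzyloxy)phenyl]-3,6,8-trimethoxy-4H-chromen-4-one | COc1c(-c2ccc(OCc3ccccc3)cc2)oc2c(OC)c(OCc3ccccc3)c(OC)c(OCc3ccccc3)c2c1=O | intermediate
23 | 5,7-dihydroxy-2-(4-hydroxyphenyl)-3,6,8-trimethoxy-4H-chromen-4-one | COc1c(O)c(OC)c2oc(-c3ccc(O)cc3)c(OC)c(=O)c2c1O | target

**Step count**

Total steps: 13. Longest linear sequence: 10 steps (steps 1–6 and 10–13); the acid branch (steps 7–9) joins at step 10.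

**Steps most likely to fail**

Step 10. The aryl anion may be protonated before it attacks the ester carbonyl, since the carbonyl of a push–pull acrylate is a weak electrophile; the reaction would then stop at the simple aryl ester. Addition to the aryne may also be less regioselective than expected. The fallback produces the same ortho-ester aryl anion without an aryne and without a proton source. It sets out from 7 and 17. They are coupled (EDC·HCl, DMAP, CH2Cl2, rt) to 3,5-bis(benzyloxy)-2-bromo-4-methoxyphenyl (E)-3-[4-(benzyloxy)phenyl]-2,3-dimethoxyprop-2-enoate F1. Bromine–lithium exchange (n-BuLi, THF, −100 °C) then triggers the 1,3 O-to-C acyl shift (anionic Fries rearrangement, known for ortho-haloaryl esters). Work-up should give (E)-1-[2,4-bis(benzyloxy)-6-hydroxy-3-methoxyphenyl]-3-[4-(benzyloxy)phenyl]-2,3-dimethoxyprop-2-en-1-one F2. K2CO3 in DMF at 60 °C closes it by addition–elimination, and the route is rejoined at 20.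

Step 8. Methylation at the α-carbon may compete with O-methylation, giving the quaternary keto ester. The fallback sets out from 14 and makes the enol ether by ketalisation and elimination, where only oxygen can carry the new methyl group. HC(OMe)3 with catalytic TsOH in MeOH at 60 °C should give methyl 3-[4-(benzyloxy)phenyl]-2,3,3-trimethoxypropanoate F3. Me3SiOTf and iPr2NEt in CH2Cl2 at 0 °C then remove methanol across C2–C3, and the route is rejoined at 16.

Step 12. Reductive loss of bromine (return to 20) or attack of methoxide on C2 with opening of the pyranone may outrun the copper-catalysed substitution at the doubly ortho-substituted C8. The fallback sets out from 21 and introduces the oxygen through boron. Miyaura borylation (B2pin2, Pd(OAc)2, SPhos, KOAc, dioxane, 90 °C) should give 5,7-bis(benzyloxy)-2-[4-(benzyloxy)phenyl]-3,6-dimethoxy-8-(4,4,5,5-tetramethyl-1,3,2-dioxaborolan-2-yl)-4H-chromen-4-one F4. Oxidation (NaBO3·4H2O, THF/H2O, rt) gives 5,7-bis(benzyloxy)-2-[4-(benzyloxy)phenyl]-8-hydroxy-3,6-dimethoxy-4H-chromen-4-one F5. Methylation (MeI, K2CO3, DMF, rt) rejoins the route at 22.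

**Further compounds**

F1 | step 10 | 3,5-bis(benzyloxy)-2-bromo-4-methoxyphenyl (E)-3-[4-(benzyloxy)phenyl]-2,3-dimethoxyprop-2-enoate | CO/C(=C(/OC)C(=O)Oc1cc(OCc2ccccc2)c(OC)c(OCc2ccccc2)c1Br)c1ccc(OCc2ccccc2)cc1
F2 | step 10 | (E)-1-[2,4-bis(benzyloxy)-6-hydroxy-3-methoxyphenyl]-3-[4-(benzyloxy)phenyl]-2,3-dimethoxyprop-2-en-1-one | Oc1cc(OCc2ccccc2)c(OC)c(OCc2ccccc2)c1C(=O)/C(OC)=C(\OC)c1ccc(OCc2ccccc2)cc1
F3 | step 8 | methyl 3-[4-(benzyloxy)phenyl]-2,3,3-trimethoxypropanoate (racemic) | COC(C(=O)OC)C(OC)(OC)c1ccc(OCc2ccccc2)cc1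
F4 | step 12 | 5,7-bis(benzyloxy)-2-[4-(benzyloxy)phenyl]-3,6-dimethoxy-8-(4,4,5,5-tetramethyl-1,3,2-dioxaborolan-2-yl)-4H-chromen-4-one | COc1c(-c2ccc(OCc3ccccc3)cc2)oc2c(B3OC(C)(C)C(C)(C)O3)c(OCc3ccccc3)c(OC)c(OCc3ccccc3)c2c1=O
F5 | step 12 | 5,7-bis(benzyloxy)-2-[4-(benzyloxy)phenyl]-8-hydroxy-3,6-dimethoxy-4H-chromen-4-one | COc1c(-c2ccc(OCc3ccccc3)cc2)oc2c(O)c(OCc3ccccc3)c(OC)c(OCc3ccccc3)c2c1=O
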